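The disconnection breaks ring C at the bond between its aromatic carbon and the benzylic CH2 of the (R)-2-oxypropyl chain, which lies ortho to the ester carbonyl carbon of that ring. A carboxylate-directed, palladium-catalysed C–H alkylation of 2,4-bis(benzyloxy)benzoic acid with (R)-propylene oxide should forge this bond at C6, the only free ortho C–H, and close the dihydroisocoumarin lactone in the same operation, with the (R) centre taken unchanged from the epoxide. The precursor is simply the dibenzyl-protected resorcylic acid with C2 blocked. The lactone is then opened, acylated with the D acid, joined to the A–B alcohol by Mitsunobu inversion and debenzylated.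

Key step: step 2

Remark: the units are lettered A (3,5-dihydroxyphenylpropanol), B (inner 3-hydroxybutanoate), C (resorcylate ring) and D (terminal 3-hydroxybutanoate); all four stereocentres of the target are (R); 1,3-bis(benzyloxy)-5-bromobenzene is taken as a catalogue compound.

Step 1
Reactants: 1 2,4-dihydroxybenzoic acid; 2 benzyl bromide
Product: 4 2,4-bis(benzyloxy)benzoic acid, via benzyl 2,4-bis(benzyloxy)benzoate 3 (not isolated)
Conditions: BnBr (3.3 equiv), K2CO3, DMF, 70 °C; then aq. KOH, MeOH, 70 °C; HCl work-up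
Reagents that add atoms: benzyl bromide (2), BrCc1ccccc1; potassium hydroxide, [K+].[OH-]
Why: Williamson O-benzylation of both phenols and the carboxylate, followed by saponification of the benzyl ester, should leave the two hydroxide-inert aryl benzyl ethers on the free acid.

Step 2
Reactants: 4 2,4-bis(benzyloxy)benzoic acid; 5 (R)-propylene oxide
Product: 7 (R)-6,8-bis(benzyloxy)-3-methylisochroman-1-one, via hydroxy acid 6 (not isolated)
Conditions: Pd(OAc)2 (10 mol%), N-acetyl-L-tert-leucine (20 mol%), KOAc (1 equiv), 5 (3 equiv), (CF3)2CHOH, 75 °C, sealed tube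
Reagents that add atoms: none
Why: The carboxylate of 4 binds divalent palladium and directs concerted metalation–deprotonation at C6 to give a five-membered aryl palladacycle, whose aryl–Pd bond opens the coordinated epoxide 5 at its CH2 terminus in a redox-neutral SN2-type step before protonolysis releases hydroxy acid 6 and the catalyst. The closest known reaction type is the Pd(OAc)2/mono-N-protected amino acid catalysed ortho C–H alkylation of benzoic acids with terminal epoxides, which delivers 3-substituted 3,4-dihydroisocoumarins. The lactone ring closes by 6-exo-trig acyl substitution of the secondary hydroxyl on the carboxyl carbon in the acidic fluoroalcohol. No stereocentre is created: C3 of 7 is the CH(CH3) carbon of the epoxide, none of whose bonds is broken, so the (R) configuration of 5 is carried over. The step needs site selectivity, which the substrate fixes because C2 carries a benzyloxy group and C6 is the only ortho C–H, and terminal regioselectivity of epoxide opening, which the steric bias of the SN2-type attack secures.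

Step 3
Reactants: 7 (R)-6,8-bis(benzyloxy)-3-methylisochroman-1-one; 8 allyl bromide
Product: 10 prop-2-en-1-yl 2,4-bis(benzyloxy)-6-[(2R)-2-hydroxypropyl]benzoate, via potassium carboxylate 9 (not isolated)
Conditions: KOH (1.2 equiv), THF–H2O, 60 °C; CO2 (quench of excess KOH); evaporate; allyl bromide, DMF, 0 °C to rt
Reagents that add atoms: potassium hydroxide, [K+].[OH-]; allyl bromide (8), C=CCBr
Why: Saponification opens the lactone and the carboxylate is then O-alkylated by SN2 on allyl bromide, a step insensitive to the two ortho substituents, while removal of excess hydroxide keeps the hydroxy ester from closing back.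

Step 4
Reactants: 11 methyl (R)-3-hydroxybutanoate; 12 benzyl 2,2,2-trichloroacetimidate
Product: 13 methyl (R)-3-(benzyloxy)butanoate
Conditions: BnOC(=NH)CCl3 (1.5 equiv), TfOH (cat.), cyclohexane–CH2Cl2, rt
Reagents that add atoms: benzyl 2,2,2-trichloroacetimidate (12), N=C(OCc1ccccc1)C(Cl)(Cl)Cl
Why: Acid-catalysed benzylation with the trichloroacetimidate runs under non-basic conditions, so the β-hydroxy ester should be etherified without elimination or loss of configuration.

Step 5
Reactants: 13 methyl (R)-3-(benzyloxy)butanoate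
Product: 14 (R)-3-(benzyloxy)butanoic acid
Conditions: LiOH, THF–H2O, 0 °C to rt; then 1 M HCl
Reagents that add atoms: lithium hydroxide, [Li+].[OH-]
Why: Saponification at low temperature should cleave the methyl ester faster than E1cB loss of benzyloxide can occur.

Step 6
Reactants: 10 prop-2-en-1-yl 2,4-bis(benzyloxy)-6-[(2R)-2-hydroxypropyl]benzoate; 14 (R)-3-(benzyloxy)butanoic acid
Product: 15 prop-2-en-1-yl 2,4-bis(benzyloxy)-6-[(2R)-2-{[(3R)-3-(benzyloxy)butanoyl]oxy}propyl]benzoate
Conditions: EDC·HCl, DMAP (0.2 equiv), CH2Cl2, 0 °C to rt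
Reagents that add atoms: none
Why: Steglich-type carbodiimide esterification of the unhindered secondary alcohol with the aliphatic acid is fast under nearly neutral conditions, so the hydroxy ester should be acylated before it can lactonise, with no stereocentre touched.

Step 7
Reactants: 15 prop-2-en-1-yl 2,4-bis(benzyloxy)-6-[(2R)-2-{[(3R)-3-(benzyloxy)butanoyl]oxy}propyl]benzoate
Product: 16 2,4-bis(benzyloxy)-6-[(2R)-2-{[(3R)-3-(benzyloxy)butanoyl]oxy}propyl]benzoic acid
Conditions: Pd(PPh3)4 (5 mol%), morpholine, THF, rt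
Reagents that add atoms: none
Why: Zerovalent palladium ionises the allyl ester to a π-allyl complex that morpholine captures (Tsuji–Trost deallylation), which should free the hindered acid under neutral conditions that spare the other esters and the benzyl ethers.

Step 8
Reactants: 17 1,3-bis(benzyloxy)-5-bromobenzene; 5 (R)-propylene oxide
Product: 19 (R)-1-[3,5-bis(benzyloxy)phenyl]propan-2-ol, via aryl Grignard reagent 18 (not isolated)
Conditions: Mg, THF, reflux; then CuBr·SMe2 (10 mol%), 5, −30 °C to 0 °C; aq. NH4Cl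
Reagents that add atoms: none
Why: Grignard formation and copper-catalysed SN2 opening of the epoxide at its CH2 terminus should give the secondary alcohol with the (R) centre of 5 untouched.

Step 9
Reactants: 20 (S)-3-hydroxybutanoic acid; 21 tert-butyldimethylsilyl chloride
Product: 23 (S)-3-[(tert-butyldimethylsilyl)oxy]butanoic acid, via bis-silylated hydroxy acid 22 (not isolated)
Conditions: TBSCl (2.2 equiv), imidazole, DMF, rt; then K2CO3, THF–H2O, rt; acidify to pH 4
Reagents that add atoms: tert-butyldimethylsilyl chloride (21), CC(C)(C)[Si](C)(C)Cl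
Why: Silylation of hydroxyl and carboxyl followed by selective hydrolysis of the labile silyl ester is the standard one-flask protection of a hydroxy acid and does not involve the stereocentre.

Step 10
Reactants: 19 (R)-1-[3,5-bis(benzyloxy)phenyl]propan-2-ol; 23 (S)-3-[(tert-butyldimethylsilyl)oxy]butanoic acid
Product: 24 (2R)-1-[3,5-bis(benzyloxy)phenyl]propan-2-yl (3S)-3-[(tert-butyldimethylsilyl)oxy]butanoate
Conditions: EDC·HCl, DMAP (0.2 equiv), CH2Cl2, 0 °C to rt
Reagents that add atoms: none
Why: Steglich-type esterification of the secondary alcohol with the β-silyloxy acid should form the A–B ester with both stereocentres as spectators.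

Step 11
Reactants: 24 (2R)-1-[3,5-bis(benzyloxy)phenyl]propan-2-yl (3S)-3-[(tert-butyldimethylsilyl)oxy]butanoate
Product: 25 (2R)-1-[3,5-bis(benzyloxy)phenyl]propan-2-yl (3S)-3-hydroxybutanoate
Conditions: HF·pyridine, pyridine–THF, 0 °C to rt
Reagents that add atoms: none
Why: Buffered fluoride should cleave the secondary silyl ether without the basic conditions that would promote β-elimination of the β-hydroxy ester.

Step 12
Reactants: 16 2,4-bis(benzyloxy)-6-[(2R)-2-{[(3R)-3-(benzyloxy)butanoyl]oxy}propyl]benzoic acid; 25 (2R)-1-[3,5-bis(benzyloxy)phenyl]propan-2-yl (3S)-3-hydroxybutanoate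
Product: 26 (2R)-4-{[(2R)-1-[3,5-bis(benzyloxy)phenyl]propan-2-yl]oxy}-4-oxobutan-2-yl 2,4-bis(benzyloxy)-6-[(2R)-2-{[(3R)-3-(benzyloxy)butanoyl]oxy}propyl]benzoate (penta-O-benzyl hansforester J)
Conditions: PPh3, DIAD, toluene, 0 °C to rt
Reagents that add atoms: none
Why: In this Mitsunobu esterification the carbinol of 25 is activated as an alkoxyphosphonium ion and displaced by the carboxylate of 16 in an SN2 step, so the hindered acyl carbon is never attacked and the (S) carbinol is inverted to the (R) ester centre of unit B.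

Step 13
Reactants: 26 penta-O-benzyl hansforester J
Product: 27 hansforester J
Conditions: H2 (1 atm), Pd(OH)2/C, EtOAc–THF, rt
Reagents that add atoms: none
Why: Hydrogenolysis over palladium should cleave the four aryl benzyl ethers and the one alkyl benzyl ether, while the four ester linkages, none of which has a benzylic C–O bond, stay intact.

Compound list
1 | 2,4-dihydroxybenzoic acid | OC(=O)c1ccc(O)cc1O | starting material
2 | benzyl bromide | BrCc1ccccc1 | starting material
3 | benzyl 2,4-bis(benzyloxy)benzoate | O=C(OCc1ccccc1)c1ccc(OCc2ccccc2)cc1OCc1ccccc1 | intermediate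
4 | 2,4-bis(benzyloxy)benzoic acid | OC(=O)c1ccc(OCc2ccccc2)cc1OCc1ccccc1 | intermediate
5 | (R)-propylene oxide | C[C@@H]1CO1 | starting material
6 | 2,4-bis(benzyloxy)-6-[(2R)-2-hydroxypropyl]benzoic acid | C[C@@H](O)Cc1cc(OCc2ccccc2)cc(OCc2ccccc2)c1C(=O)O | intermediate
7 | (R)-6,8-bis(benzyloxy)-3-methylisochroman-1-one | C[C@@H]1Cc2cc(OCc3ccccc3)cc(OCc3ccccc3)c2C(=O)O1 | intermediate
8 | allyl bromide | C=CCBr | starting material
9 | potassium 2,4-bis(benzyloxy)-6-[(2R)-2-hydroxypropyl]benzoate | C[C@@H](O)Cc1cc(OCc2ccccc2)cc(OCc2ccccc2)c1C(=O)[O-].[K+] | intermediate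
10 | prop-2-en-1-yl 2,4-bis(benzyloxy)-6-[(2R)-2-hydroxypropyl]benzoate | C[C@@H](O)Cc1cc(OCc2ccccc2)cc(OCc2ccccc2)c1C(=O)OCC=C | intermediate
11 | methyl (R)-3-hydroxybutanoate | C[C@@H](O)CC(=O)OC | starting material
12 | benzyl 2,2,2-trichloroacetimidate | N=C(OCc1ccccc1)C(Cl)(Cl)Cl | starting material
13 | methyl (R)-3-(benzyloxy)butanoate | C[C@@H](OCc1ccccc1)CC(=O)OC | intermediate
14 | (R)-3-(benzyloxy)butanoic acid | C[C@@H](OCc1ccccc1)CC(=O)O | intermediate
15 | prop-2-en-1-yl 2,4-bis(benzyloxy)-6-[(2R)-2-{[(3R)-3-(benzyloxy)butanoyl]oxy}propyl]benzoate | C[C@@H](OC(=O)C[C@@H](C)OCc1ccccc1)Cc1cc(OCc2ccccc2)cc(OCc2ccccc2)c1C(=O)OCC=C | intermediate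
16 | 2,4-bis(benzyloxy)-6-[(2R)-2-{[(3R)-3-(benzyloxy)butanoyl]oxy}propyl]benzoic acid | C[C@@H](OC(=O)C[C@@H](C)OCc1ccccc1)Cc1cc(OCc2ccccc2)cc(OCc2ccccc2)c1C(=O)O | intermediate
17 | 1,3-bis(benzyloxy)-5-bromobenzene | Brc1cc(OCc2ccccc2)cc(OCc2ccccc2)c1 | starting material
18 | [3,5-bis(benzyloxy)phenyl]magnesium bromide | Br[Mg]c1cc(OCc2ccccc2)cc(OCc2ccccc2)c1 | intermediate
19 | (R)-1-[3,5-bis(benzyloxy)phenyl]propan-2-ol | C[C@@H](O)Cc1cc(OCc2ccccc2)cc(OCc2ccccc2)c1 | intermediate
20 | (S)-3-hydroxybutanoic acid | C[C@H](O)CC(=O)O | starting material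
21 | tert-butyldimethylsilyl chloride | CC(C)(C)[Si](C)(C)Cl | starting material
22 | tert-butyldimethylsilyl (3S)-3-[(tert-butyldimethylsilyl)oxy]butanoate | C[C@H](O[Si](C)(C)C(C)(C)C)CC(=O)O[Si](C)(C)C(C)(C)C | intermediate
23 | (S)-3-[(tert-butyldimethylsilyl)oxy]butanoic acid | C[C@H](O[Si](C)(C)C(C)(C)C)CC(=O)O | intermediate
24 | (2R)-1-[3,5-bis(benzyloxy)phenyl]propan-2-yl (3S)-3-[(tert-butyldimethylsilyl)oxy]butanoate | C[C@H](O[Si](C)(C)C(C)(C)C)CC(=O)O[C@H](C)Cc1cc(OCc2ccccc2)cc(OCc2ccccc2)c1 | intermediate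
25 | (2R)-1-[3,5-bis(benzyloxy)phenyl]propan-2-yl (3S)-3-hydroxybutanoate | C[C@H](O)CC(=O)O[C@H](C)Cc1cc(OCc2ccccc2)cc(OCc2ccccc2)c1 | intermediate
26 | penta-O-benzyl hansforester J | C[C@H](Cc1cc(OCc2ccccc2)cc(OCc2ccccc2)c1)OC(=O)C[C@@H](C)OC(=O)c1c(OCc2ccccc2)cc(OCc2ccccc2)cc1C[C@@H](C)OC(=O)C[C@@H](C)OCc1ccccc1 | intermediate
27 | hansforester J | C[C@H](Cc1cc(O)cc(O)c1)OC(=O)C[C@@H](C)OC(=O)c1c(O)cc(O)cc1C[C@@H](C)OC(=O)C[C@@H](C)O | target

Total step count: 13 steps.
Longest linear sequence: 7 steps (steps 1, 2, 3, 6, 7, 12, 13) from 2,4-dihydroxybenzoic acid.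

Steps most likely to fail

Step 2. The electron-rich 2,4-dialkoxybenzoate may undergo decarboxylative palladation or protodecarboxylation, or the fluoroalcohol may consume the volatile epoxide faster than C–H alkylation proceeds, so that conversion to the lactone stalls. The fallback sets out from alcohol 19 and builds the carboxyl group onto the ring that already carries the side chain. NBS (1.0 equiv) in MeCN at 0 °C should brominate the position ortho to the side chain and para to one benzyloxy group, the site between the two ethers being more hindered, to give (R)-1-[3,5-bis(benzyloxy)-2-bromophenyl]propan-2-ol F1. Treatment with n-BuLi (2.2 equiv) in THF at −78 °C (alkoxide formation, then bromine–lithium exchange), a CO2 quench and acidic work-up with TsOH should give hydroxy acid 6, which closes to lactone 7, where the fallback rejoins the route.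

Step 12. The activated β-hydroxy ester may lose the oxyphosphonium group by β-elimination to the crotonate instead of undergoing SN2 displacement, or inversion may be incomplete. The fallback sets out from 19 and 16, forms the hindered ester by acyl substitution with retention, and therefore uses the (R)-configured alcohol. Heating 19 with 2,2,6-trimethyl-4H-1,3-dioxin-4-one in xylene at 130 °C (acylketene trapping) should give (R)-1-[3,5-bis(benzyloxy)phenyl]propan-2-yl 3-oxobutanoate F2. Noyori hydrogenation of F2 (H2, 10 bar, RuCl2[(R)-BINAP], EtOH, 50 °C), in which the catalyst sets the new (R) carbinol, should give (2R)-1-[3,5-bis(benzyloxy)phenyl]propan-2-yl (3R)-3-hydroxybutanoate F3. Acid 16 is converted with oxalyl chloride and catalytic DMF in CH2Cl2 into 2,4-bis(benzyloxy)-6-[(2R)-2-{[(3R)-3-(benzyloxy)butanoyl]oxy}propyl]benzoyl chloride F4. F4 is then coupled with F3 (Et3N, DMAP, toluene, 40 °C) to rejoin the route at 26.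

Step 3. The hydroxy ester may close back to lactone 7 by intramolecular transesterification during alkylation or handling. The fallback sets out from potassium salt 9, masks the carbinol as a silyl ether and reverses the order of the two esterifications. TBSCl (2.5 equiv) and imidazole in DMF should give tert-butyldimethylsilyl 2,4-bis(benzyloxy)-6-[(2R)-2-[(tert-butyldimethylsilyl)oxy]propyl]benzoate F5. Its silyl ester is cleaved in the same flask with K2CO3 in THF–H2O to give 2,4-bis(benzyloxy)-6-[(2R)-2-[(tert-butyldimethylsilyl)oxy]propyl]benzoic acid F6. Mitsunobu esterification of F6 with alcohol 25 (PPh3, DIAD, toluene), with inversion at the carbinol of unit B, should give the silyl-protected A–B–C triester F7. HF·pyridine in pyridine–THF then frees the A–B–C hydroxy triester F8, and EDC·HCl/DMAP acylation of F8 with acid 14 rejoins the route at 26.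

Further compounds
F1 | step 2 | (R)-1-[3,5-bis(benzyloxy)-2-bromophenyl]propan-2-ol | C[C@@H](O)Cc1cc(OCc2ccccc2)cc(OCc2ccccc2)c1Br
F2 | step 12 | (R)-1-[3,5-bis(benzyloxy)phenyl]propan-2-yl 3-oxobutanoate | CC(=O)CC(=O)O[C@H](C)Cc1cc(OCc2ccccc2)cc(OCc2ccccc2)c1
F3 | step 12 | (2R)-1-[3,5-bis(benzyloxy)phenyl]propan-2-yl (3R)-3-hydroxybutanoate | C[C@@H](O)CC(=O)O[C@H](C)Cc1cc(OCc2ccccc2)cc(OCc2ccccc2)c1
F4 | step 12 | 2,4-bis(benzyloxy)-6-[(2R)-2-{[(3R)-3-(benzyloxy)butanoyl]oxy}propyl]benzoyl chloride | C[C@@H](OC(=O)C[C@@H](C)OCc1ccccc1)Cc1cc(OCc2ccccc2)cc(OCc2ccccc2)c1C(=O)Cl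
F5 | step 3 | tert-butyldimethylsilyl 2,4-bis(benzyloxy)-6-[(2R)-2-[(tert-butyldimethylsilyl)oxy]propyl]benzoate | C[C@@H](O[Si](C)(C)C(C)(C)C)Cc1cc(OCc2ccccc2)cc(OCc2ccccc2)c1C(=O)O[Si](C)(C)C(C)(C)C
F6 | step 3 | 2,4-bis(benzyloxy)-6-[(2R)-2-[(tert-butyldimethylsilyl)oxy]propyl]benzoic acid | C[C@@H](O[Si](C)(C)C(C)(C)C)Cc1cc(OCc2ccccc2)cc(OCc2ccccc2)c1C(=O)O
F7 | step 3 | (2R)-4-{[(2R)-1-[3,5-bis(benzyloxy)phenyl]propan-2-yl]oxy}-4-oxobutan-2-yl 2,4-bis(benzyloxy)-6-[(2R)-2-[(tert-butyldimethylsilyl)oxy]propyl]benzoate | C[C@H](Cc1cc(OCc2ccccc2)cc(OCc2ccccc2)c1)OC(=O)C[C@@H](C)OC(=O)c1c(OCc2ccccc2)cc(OCc2ccccc2)cc1C[C@@H](C)O[Si](C)(C)C(C)(C)C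
F8 | step 3 | (2R)-4-{[(2R)-1-[3,5-bis(benzyloxy)phenyl]propan-2-yl]oxy}-4-oxobutan-2-yl 2,4-bis(benzyloxy)-6-[(2R)-2-hydroxypropyl]benzoate | C[C@H](Cc1cc(OCc2ccccc2)cc(OCc2ccccc2)c1)OC(=O)C[C@@H](C)OC(=O)c1c(OCc2ccccc2)cc(OCc2ccccc2)cc1C[C@@H](C)O
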